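Atoms carry their numbers from the target SMILES. The cage is cut at C7–C26 and C9–C11: the tertiary carbinol C26 sits β to the C9 ketone, and the ring C11–C2–C4–C26–C14–C13 is a dimedone-type 1,3-dione whose enol ether belongs to the pyranone. One operation closes the oxolane (aldehyde enamine C7 onto the C26 ketone) and then the bicyclo[2.2.2]octene (C11 dienolate onto the same aldehyde carbon C9). The precursor is a (2S)-2-phenyl-2,3-dihydrochromene-4,5-dione with a methyl group on C11 and a CH2–O–CH(CH3)–CHO arm on C4; only C18 is fixed, the three labile centres C4, C7 and C11 are carried as mixtures.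

Key step: step 6

Design points
- Locants inside names are chromene locants; bare labels are target-SMILES numbers. Chromene O1/C2/C3/C4/C4a/C5/C6/C7/C8/C8a = O25/C18/C17/C15/C14/C26/C4/C2/C11/C13.
- Target check: C4 R, C7 S, C11 R, C18 S, C26 R. The oxolane can bridge C4 and C7 on one flank of the bicyclooctene only, so the cage has a single relative configuration; the open question is its sense against C18.
- The ring oxygen must end on C13 (next to the methyl-bearing C11) and the free ketone on C26 (next to the arm-bearing C4). Cyclising an unsymmetrical trione cannot guarantee this, so the oxygen is fixed first, as a 4-pyranone on symmetric 2-acetyldimedone. In that pyranone C11–H (doubly vinylogous) and C4–H (α′) are the only acidic sp3 positions and differ widely in acidity.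
- Saturated C17–H2 is an α′ position with O25 as β-leaving group, so phenyl and C18 are introduced only after all strong-base chemistry.
- The arm stereocentre becomes the enamine carbon C7, so the arm is used racemic. The aldehyde is carried as a vinyl group and released at neutral pH.
- The amine is a hindered secondary one; a primary amine would open the pyranone at C13 to an NH-enaminone. C7 becomes quaternary in the first aldol, so the catalyst acts through C7; only C11 is dictated by geometry.
- From step 3 on, the compounds are mixtures at C4, C11 and C7; none needs separating.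

Assumption: the absolute sense of induction of the two chiral catalysts (steps 4 and 6) is taken as argued in the Why lines; both exist as antipodes, so the antipode would be substituted if the sense proved opposite.

Step 1
Reactants: 1 2-acetyl-5,5-dimethylcyclohexane-1,3-dione; 2 N,N-dimethylformamide dimethyl acetal
Product: 4 7,7-dimethyl-7,8-dihydro-4H-chromene-4,5(6H)-dione, via enaminone 3 (not isolated)
Conditions: 2 (1.5 equiv), toluene, 90 °C; then AcOH, 100 °C
Reagents that add atoms: N,N-dimethylformamide dimethyl acetal, COC(OC)N(C)C
Why: Condensation of the acetyl methyl group with the amide acetal gives the enaminone, and acid then drives 6-endo addition–elimination of the enol oxygen with loss of dimethylamine (the standard chromone annulation); because 1 is symmetric the ring oxygen can be placed in only one way, which fixes C13 and C26 for the rest of the route.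

Step 2
Reactants: 5 (±)-but-3-en-2-ol; 6 paraformaldehyde
Product: 7 (±)-3-(chloromethoxy)but-1-ene
Conditions: (CH2O)n, Me3SiCl, CH2Cl2, 0 °C → rt; concentrated and used crude
Reagents that add atoms: paraformaldehyde (as formaldehyde), C=O; chlorotrimethylsilane, C[Si](C)(C)Cl
Why: Chloromethylation of an alcohol through its hemiformal and chloride capture of the oxocarbenium ion is the usual preparation of α-chloro ethers; the carbinol centre is used racemic because it becomes the enamine carbon C7 in step 6.

Step 3
Reactants: 4 7,7-dimethyl-7,8-dihydro-4H-chromene-4,5(6H)-dione; 7 (±)-3-(chloromethoxy)but-1-ene; 8 iodomethane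
Product: 10 6-[(but-3-en-2-yloxy)methyl]-7,7,8-trimethyl-7,8-dihydro-4H-chromene-4,5(6H)-dione (mixture of racemic diastereomers), via monoalkylated dienolate 9 (not isolated)
Conditions: LiHMDS (1.05 equiv), THF, −78 °C; LDA (1.1 equiv), −78 → −40 °C; 7 (1.05 equiv), −78 °C; then MeI (3 equiv), DMPU, −78 → 0 °C
Reagents that add atoms: 3-(chloromethoxy)but-1-ene (7), CC(OCCl)C=C; iodomethane (8), CI
Why: Sequential dianion alkylation: the first base removes the doubly vinylogous C11–H, the second the only remaining sp3 α-hydrogen at C4 (C17 and C18 are vinylic here), the more basic C4 enolate takes the α-chloro ether and the stabilised C11 anion then takes iodomethane with return of the pyranone conjugation, while the quaternary C2 next to both sites suppresses double alkylation; the new centres are left uncontrolled because they equilibrate in step 6.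

Step 4
Reactants: 10 6-[(but-3-en-2-yloxy)methyl]-7,7,8-trimethyl-7,8-dihydro-4H-chromene-4,5(6H)-dione; 11 phenylboronic acid
Product: 12 (2S)-6-[(but-3-en-2-yloxy)methyl]-7,7,8-trimethyl-2-phenyl-2,3,7,8-tetrahydro-4H-chromene-4,5(6H)-dione (epimer mixture at chromene C6, C8 and the side-chain carbon)
Conditions: [RhCl(C2H4)2]2 (2.5 mol%), (1S,4S)-2,5-diphenylbicyclo[2.2.2]octa-2,5-diene (5.5 mol%), KOH (10 mol%), PhB(OH)2 (2 equiv), 1,4-dioxane/H2O (10:1), 30 °C
Reagents that add atoms: phenylboronic acid, OB(O)c1ccccc1
Why: Rhodium-catalysed asymmetric 1,4-addition of an arylboronic acid to a chromone-type 4-pyranone (Hayashi–Miyaura reaction): aryl–rhodium inserts the only β-unsubstituted enone C17=C18, the chiral diene selects the face and so sets C18 (S) independently of the remote labile centres, the isolated vinyl group is inert to aryl–rhodium, and no strong base touches the molecule once the enolisable C17–H2 exists.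

Step 5
Reactants: 12 (2S)-6-[(but-3-en-2-yloxy)methyl]-7,7,8-trimethyl-2-phenyl-2,3,7,8-tetrahydro-4H-chromene-4,5(6H)-dione
Product: 13 2-{[(2S)-7,7,8-trimethyl-4,5-dioxo-2-phenyl-3,4,5,6,7,8-hexahydro-2H-chromen-6-yl]methoxy}propanal (epimer mixture at C4, C11 and C7)
Conditions: OsO4 (2 mol%), NaIO4 (4 equiv), 2,6-lutidine (2 equiv), 1,4-dioxane/H2O (3:1), rt; used crude
Reagents that add atoms: osmium tetroxide (catalytic oxygen carrier), O=[Os](=O)(=O)=O; sodium periodate (terminal oxidant), [Na+].[O-]I(=O)(=O)=O
Why: Lemieux–Johnson oxidation: osmium tetroxide dihydroxylates only the monosubstituted alkene (the tetrasubstituted, acceptor-substituted C13=C14 is inert) and periodate cleaves the diol at buffered neutral pH, which avoids acid-induced reopening of the vinylogous-ester ring and base-induced β-elimination at C4 or C17.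

Step 6
Reactants: 13 2-{[(2S)-7,7,8-trimethyl-4,5-dioxo-2-phenyl-3,4,5,6,7,8-hexahydro-2H-chromen-6-yl]methoxy}propanal
Product: 15 C9 carbinol of the target (4R,7R,9S,11S,18S,26R; drawn as the 9S epimer, the 9R epimer serves equally), via oxolane hydroxy aldehyde 14 (not isolated)
Conditions: (S)-α,α-diphenylprolinol trimethylsilyl ether (20 mol%), PhCO2H (20 mol%), toluene, 0 °C → rt; then MeCN, LiCl (3 equiv), DBU (1.2 equiv), 0 °C
Reagents that add atoms: none
Why: The hindered secondary amine converts the aldehyde of 13 (C7 epimers converge) into one enamine whose C7 adds to the C26 ketone of the interconverting C4 epimers to give oxolane 14 after iminium hydrolysis, and LiCl/DBU then forms the C11=C13–C14=C15–O dienolate (C11 epimers converge), whose γ-carbon adds to the now non-enolisable aldehyde carbon C9. Both events are known reaction types: the amine-catalysed enolexo aldolisation of a tethered α-oxy carbonyl compound onto a ketone, and the bridged intramolecular aldol of cyclohexanone-type enolates that gives bicyclo[2.2.2]octanols. The oxolane closes 5-(enolexo)-exo-trig; the second bond closes two six-membered rings at once, 6-exo-trig at the aldehyde, enolendo with respect to ring C9–C11–C13–C14–C26–C7 and enolexo with respect to ring C9–C11–C2–C4–C26–C7. C7 is set by the shielded face of the enamine (the (S)-catalyst with the alkoxy group cis to nitrogen should deliver 7S), C26 and C4 follow from C7 through an open transition state that keeps C9 anti to the carbonyl oxygen and through the obligatory cis ring fusion (dynamic kinetic resolution at C4), C11 can bond only on the face that carries the formyl group, and the C9 carbinol centre (9S expected from lithium bridging to O15) is erased in step 7. The step needs the cage sense to be imposed against the remote C18, which should hold if the first aldol is not reversed before the lithium-templated second closure; it needs C26 as the acceptor, secured because C26 is the only carbonyl within five-ring reach of C7 and shares its enol-ether donor with C15, so it is more electrophilic than a simple vinylogous ester; and it needs deprotonation at C11 and not at C17, which reversible, thermodynamic deprotonation should favour. A mono-aldol with the formyl group turned away from C14 cannot close and can re-enter only by retro-aldol.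

Step 7
Reactants: 15 C9 carbinol of the target
Product: 16 CNP0322161.1 (4R,7S,11R,18S,26R)
Conditions: Dess–Martin periodinane (1.5 equiv), pyridine (3 equiv), CH2Cl2, 0 °C → rt
Reagents that add atoms: none
Why: Dess–Martin oxidation of the secondary C9 carbinol to the ketone under buffered neutral conditions; the tertiary bridgehead alcohol at C26 cannot be oxidised or dehydrated, no enolisable position flanks C9, and the absence of base protects the β-hydroxy ketone from retro-aldol cleavage.

Compound list
1 | 2-acetyl-5,5-dimethylcyclohexane-1,3-dione (2-acetyldimedone, enol form) | CC(=O)C1=C(O)CC(C)(C)CC1=O | starting material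
2 | N,N-dimethylformamide dimethyl acetal | COC(OC)N(C)C | starting material
3 | 2-[(2E)-3-(dimethylamino)prop-2-enoyl]-3-hydroxy-5,5-dimethylcyclohex-2-en-1-one | CN(C)/C=C/C(=O)C1=C(O)CC(C)(C)CC1=O | intermediate (not isolated)
4 | 7,7-dimethyl-7,8-dihydro-4H-chromene-4,5(6H)-dione | CC1(C)CC(=O)C2=C(C1)OC=CC2=O | intermediate
5 | (±)-but-3-en-2-ol | CC(O)C=C | starting material
6 | paraformaldehyde (formaldehyde source) | C=O | starting material
7 | (±)-3-(chloromethoxy)but-1-ene | CC(OCCl)C=C | intermediate
8 | iodomethane | CI | starting material
9 | 6-[(but-3-en-2-yloxy)methyl]-7,7-dimethyl-7,8-dihydro-4H-chromene-4,5(6H)-dione, present as its C8 lithium dienolate (racemic, two diastereomers) | C=CC(C)OCC1C(=O)C2=C(CC1(C)C)OC=CC2=O | intermediate (not isolated)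
10 | 6-[(but-3-en-2-yloxy)methyl]-7,7,8-trimethyl-7,8-dihydro-4H-chromene-4,5(6H)-dione (racemic; mixture at chromene C6, C8 and the side-chain carbon) | C=CC(C)OCC1C(=O)C2=C(OC=CC2=O)C(C)C1(C)C | intermediate
11 | phenylboronic acid | OB(O)c1ccccc1 | starting material
12 | (2S)-6-[(but-3-en-2-yloxy)methyl]-7,7,8-trimethyl-2-phenyl-2,3,7,8-tetrahydro-4H-chromene-4,5(6H)-dione (C18 S; mixture at C4, C11 and the side-chain carbon) | CC1C(C)(C)C(COC(C)C=C)C(=O)C2=C1O[C@H](c1ccccc1)CC2=O | intermediate
13 | 2-{[(2S)-7,7,8-trimethyl-4,5-dioxo-2-phenyl-3,4,5,6,7,8-hexahydro-2H-chromen-6-yl]methoxy}propanal (C18 S; mixture at C4, C11 and C7) | CC1C(C)(C)C(COC(C)C=O)C(=O)C2=C1O[C@H](c1ccccc1)CC2=O | intermediate (key-step precursor)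
14 | oxolane hydroxy aldehyde: oxolane C4–C5–O6–C7–C26 cis-fused to the carbocycle, OH on C26, C7 bearing CH3 and CHO with CHO on the face of C14 (4R,7S,18S,26R; C11 unassigned) | CC1C(C)(C)[C@@H]2CO[C@](C)(C=O)[C@]2(O)C2=C1O[C@H](c1ccccc1)CC2=O | intermediate (not isolated)
15 | C9 carbinol of the target (4R,7R,9S,11S,18S,26R; the changed letters at C7 and C11 reflect CIP priorities only) | CC1(C)[C@@H]2CO[C@]3(C)[C@@H](O)[C@@]1(C)C1=C(C(=O)C[C@@H](c4ccccc4)O1)[C@]23O | intermediate (key-step product)
16 | CNP0322161.1, cage ketol (4R,7S,11R,18S,26R) | CC1(C)[C@@H]2CO[C@]3(C)C(=O)[C@@]1(C)C1=C(C(=O)C[C@@H](c4ccccc4)O1)[C@]23O | target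

Total steps: 7. Longest linear sequence: 6 (steps 1, 3, 4, 5, 6, 7; the branch through step 2 is equally long).

Steps most likely to fail

1. Step 6. The first aldol may revert before the second closure, so that the cage sense is no longer imposed by the amine. The base may enolise C17 instead of C11, leading to closure through C17 or to β-elimination of O25 with loss of configuration at C18. The arm may also be expelled from the C4 enolate. Fallback: postpone the C18 centre. Setting out from 10, the cleavage conditions of step 5 give the pyranone aldehyde 2-[(7,7,8-trimethyl-4,5-dioxo-5,6,7,8-tetrahydro-4H-chromen-6-yl)methoxy]propanal F1. The amine/base sequence of step 6 is then run on this substrate, whose C17 is vinylic, so neither an α′-enolate nor β-elimination is possible and only enantiocontrol is asked of the amine. It passes through the oxolane hydroxy aldehyde of the pyranone series F2 (not isolated) to the cage pyranone carbinol F3. Palladium(II)-catalysed asymmetric conjugate addition of phenylboronic acid (Pd(OCOCF3)2, (R)-t-BuPyOX, NH4PF6, H2O, ClCH2CH2Cl, 40 °C; the vinyl group that excluded palladium in step 4 is gone) on this rigid single compound sets C18 and comes back to the route at 15.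

2. Step 3. The hard chloromethyl ether may alkylate on oxygen, or proton transfer between the two anionic sites may send the arm to C11 and the methyl group to C4. Fallback: separate the two events and attach the arm by conjugate addition. Setting out from 4, the monoanion alone is methylated (LiHMDS, MeI) to 7,7,8-trimethyl-7,8-dihydro-4H-chromene-4,5(6H)-dione F4. The C4 position is then α-methylenated with paraformaldehyde and diisopropylammonium trifluoroacetate (the tertiary C11–H cannot give an alkene) to 7,7,8-trimethyl-6-methylidene-7,8-dihydro-4H-chromene-4,5(6H)-dione F5. Trimethylphosphine-catalysed oxa-Michael addition of alcohol 5 to the exocyclic enone comes back to the route at 10.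

3. Step 4. Facial control may be incomplete on the stereoisomeric mixture, or the acidic C11–H may consume aryl–rhodium by protonolysis. Fallback: give up induction at this stage and separate at the cage. Setting out from 10, achiral [Rh(OH)(cod)]2 with excess boronic acid gives the C18-epimeric mixture of 12 F6. Steps 5 and 6 are run on it, through the C18-epimeric mixture of 13 F7 and through 14 together with the C18 epimer of 14 F8 (not isolated). Because the amine fixes the cage irrespective of the remote C18, the outcome should be 15 and the C18 epimer of 15 F9, two rigid diastereomers that are separated by chromatography; the route is rejoined at 15.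

Further compounds
F1 | step 6 | 2-[(7,7,8-trimethyl-4,5-dioxo-5,6,7,8-tetrahydro-4H-chromen-6-yl)methoxy]propanal (stereoisomer mixture) | CC1C(C)(C)C(COC(C)C=O)C(=O)C2=C1OC=CC2=O
F2 | step 6 | oxolane hydroxy aldehyde of the pyranone series (not isolated) | CC1C(C)(C)[C@@H]2CO[C@](C)(C=O)[C@]2(O)C2=C1OC=CC2=O
F3 | step 6 | cage pyranone carbinol (15 without phenyl, C17=C18) | CC1(C)[C@@H]2CO[C@]3(C)[C@@H](O)[C@@]1(C)C1=C(C(=O)C=CO1)[C@]23O
F4 | step 3 | 7,7,8-trimethyl-7,8-dihydro-4H-chromene-4,5(6H)-dione (racemic) | CC1C(C)(C)CC(=O)C2=C1OC=CC2=O
F5 | step 3 | 7,7,8-trimethyl-6-methylidene-7,8-dihydro-4H-chromene-4,5(6H)-dione (racemic) | CC1C(C)(C)C(=C)C(=O)C2=C1OC=CC2=O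
F6 | step 4 | C18-epimeric mixture of 12 | CC1C(C)(C)C(COC(C)C=C)C(=O)C2=C1OC(c1ccccc1)CC2=O
F7 | step 4 | C18-epimeric mixture of 13 | CC1C(C)(C)C(COC(C)C=O)C(=O)C2=C1OC(c1ccccc1)CC2=O
F8 | step 4 | C18 epimer of 14 (not isolated) | CC1C(C)(C)[C@@H]2CO[C@](C)(C=O)[C@]2(O)C2=C1O[C@@H](c1ccccc1)CC2=O
F9 | step 4 | C18 epimer of 15 | CC1(C)[C@@H]2CO[C@]3(C)[C@@H](O)[C@@]1(C)C1=C(C(=O)C[C@H](c4ccccc4)O1)[C@]23O
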